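**Assumptions (one line each)**
- The target has no stereocentres. It is achiral, so "single enantiomer" does not apply, and the only stereo-element in the route (the ring-closing-metathesis alkene geometry) is removed by hydrogenation.
- The chain is taken as 16 CH2 groups, giving a 22-membered ring.
- 1-Bromo-3-iodo-5-methoxybenzene (6) is taken as commercially available.

**Retrosynthesis**
1. Final disconnection: aryl methyl ethers ← free phenols (BBr3).
2. The saturated 22-membered metacyclophane comes from H2 reduction of the ring-closing-metathesis (RCM) product. RCM of a bis(ω-alkenyl) diaryl ether closes the macrocycle, with (CH2)7 on each arm.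
3. The two arms come from a double B-alkyl Suzuki coupling of a dibromo diaryl ether with 9-(non-8-enyl)-9-BBN.
4. The diaryl ether comes from Cu-catalysed Ullmann coupling of 2-bromo-4,6-dimethoxyphenol with 1-bromo-3-iodo-5-methoxybenzene, which is selective for C–I over C–Br.
5. The phenol comes from 1-bromo-3,5-dimethoxybenzene by Vilsmeier formylation and then Dakin (Baeyer–Villiger) oxidation. Ring order: diaryl ether, then both chains, then the macrocycle by RCM.

**Route**

Step 1
Reactants: 1 (1-bromo-3,5-dimethoxybenzene); 2 (N,N-dimethylformamide)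
Product: 3 (2-bromo-4,6-dimethoxybenzaldehyde)
Conditions: POCl3, DMF, 0 °C→80 °C; then aq. NaOAc, 0 °C
Reagents that add atoms: DMF, CN(C)C=O (gives the CHO carbon); H2O, O (workup; hydrolyses the iminium to the aldehyde)
Why: Vilsmeier–Haack formylation goes at C2, which is ortho to one OMe and para to the other, and is less hindered than the position between the two OMe groups. Formylation at C2 puts CHO ortho to Br.

Step 2
Reactants: 3; 4 (mCPBA)
Product: 5 (2-bromo-4,6-dimethoxyphenol)
Conditions: mCPBA, CH2Cl2, 0 °C→rt; then K2CO3, MeOH, rt
Reagents that add atoms: mCPBA, OOC(=O)c1cccc(Cl)c1 (its O ends up as the phenol O)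
Why: Dakin/Baeyer–Villiger oxidation. The electron-rich aryl group (ortho and para OMe) migrates preferentially to give the aryl formate, and methanolysis releases the phenol, which now carries OH, OMe, Br and OMe in the ring-B pattern of the target.

Step 3
Reactants: 5; 6 (1-bromo-3-iodo-5-methoxybenzene)
Product: 7 (1-bromo-3-(2-bromo-4,6-dimethoxyphenoxy)-5-methoxybenzene)
Conditions: CuI (10 mol%), picolinic acid (20 mol%), K3PO4, DMSO, 80 °C
Reagents that add atoms: none (6 is a reactant; HI is lost)
Why: Ullmann-type C–O coupling with a Cu/picolinate catalyst, which tolerates hindered 2,6-disubstituted phenols. It reacts at the C–I bond and leaves both C–Br bonds for Step 5.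

Step 4 (reagent preparation, used in situ)
Reactants: 8 (nona-1,8-diene); 9 (9-BBN)
Product: 10 (9-(non-8-en-1-yl)-9-borabicyclo[3.3.1]nonane)
Conditions: 9-BBN (1 equiv per diene), THF, 0 °C→rt, 3 h
Reagents that add atoms: none
Why: 9-BBN hydroborates the terminal alkene anti-Markovnikov and much faster than the 1,1-disubstituted alternative, so it gives the primary alkylborane and leaves the other terminal alkene untouched. The diene is used in slight excess over 9-BBN to limit bis-hydroboration.

Step 5
Reactants: 7; 10 (2.6 equiv)
Product: 11 (1-(non-8-en-1-yl)-3-[2-(non-8-en-1-yl)-4,6-dimethoxyphenoxy]-5-methoxybenzene)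
Conditions: Pd(dppf)Cl2 (10 mol%), K3PO4 (aq.), THF, 65 °C
Reagents that add atoms: none (10 is a numbered reactant)
Why: B-alkyl Suzuki–Miyaura coupling installs both (CH2)7CH=CH2 arms in one operation, and terminal alkenes survive these conditions. This sets the 7 + 7 carbon split needed for the 16-carbon chain.

Step 6
Reactants: 11
Product: 12 (macrocyclic alkene, E/Z mixture; 22-membered ring)
Conditions: Grubbs II (5–10 mol%), CH2Cl2, 2 mM, 40 °C, 12 h
Reagents that add atoms: none (ethylene is lost)
Why: Ring-closing metathesis under high dilution forms the C16 chain as a CH=CH-containing ring (7 + 2 + 7 carbons). The alkene geometry is irrelevant because it is hydrogenated next.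

Step 7
Reactants: 12
Product: 13 (saturated macrocyclic trimethyl ether)
Conditions: H2 (1 atm), 10% Pd/C, EtOAc, rt
Reagents that add atoms: none (H2 adds only hydrogen)
Why: Catalytic hydrogenation reduces the alkene. Aryl methyl ethers and the diaryl ether are inert, and no halogen remains.

Step 8
Reactants: 13
Product: 14 (Grevirobstol B)
Conditions: BBr3 (6 equiv), CH2Cl2, −78 °C→rt, 6 h; then aq. NaHCO3 workup
Reagents that add atoms: none
Why: BBr3 cleaves aryl methyl ethers to the three phenols. Diaryl ethers and the alkyl chain are stable at these temperatures.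

**Final check**
- Ring A is 1-OH, 3-OAr, 5-chain (meta), from anisole 6.
- Ring B is OAr, with an ortho chain (from Br), an ortho OH, and a para OH. This matches Oc1c(O)cc(O)cc1C.
- Ring size is 3 + 1 + 2 + 16 = 22.
- Formula: 11 is C33H48O4; RCM gives C31H44O4; H2 gives C31H46O4; losing three CH2 gives C28H40O4 (target).
- Every functional group survives each step. The two Br atoms are present only until Step 5, and the methyl ethers are removed last.

**Compound list**
1 | 1-bromo-3,5-dimethoxybenzene | COc1cc(Br)cc(OC)c1 | starting material
2 | N,N-dimethylformamide | CN(C)C=O | starting material (reagent)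
3 | 2-bromo-4,6-dimethoxybenzaldehyde | O=Cc1c(Br)cc(OC)cc1OC | intermediate
4 | mCPBA | OOC(=O)c1cccc(Cl)c1 | starting material (reagent)
5 | 2-bromo-4,6-dimethoxyphenol | COc1cc(Br)c(O)c(OC)c1 | intermediate
6 | 1-bromo-3-iodo-5-methoxybenzene | COc1cc(Br)cc(I)c1 | starting material
7 | 1-bromo-3-(2-bromo-4,6-dimethoxyphenoxy)-5-methoxybenzene | COc1cc(Br)cc(Oc2c(Br)cc(OC)cc2OC)c1 | intermediate
8 | nona-1,8-diene | C=CCCCCCC=C | starting material
9 | 9-BBN (9-borabicyclo[3.3.1]nonane) | B1C2CCCC1CCC2 | starting material
10 | 9-(non-8-en-1-yl)-9-BBN | C=CCCCCCCCB1C2CCCC1CCC2 | intermediate (reagent)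
11 | bis(non-8-enyl) diaryl ether | C=CCCCCCCCc1cc(OC)cc(Oc2c(CCCCCCCC=C)cc(OC)cc2OC)c1 | intermediate
12 | macrocyclic alkene (E/Z) | COc1cc2cc(c1)Oc1c(OC)cc(OC)cc1CCCCCCCC=CCCCCCCC2 | intermediate
13 | saturated trimethyl ether macrocycle | COc1cc2cc(c1)Oc1c(OC)cc(OC)cc1CCCCCCCCCCCCCCCC2 | intermediate
14 | Grevirobstol B (no stereocentres) | Oc1cc2cc(c1)Oc1c(O)cc(O)cc1CCCCCCCCCCCCCCCC2 | target

**Totals**
- Total steps: 8, including the in-situ borane preparation.
- Longest linear sequence: 7 steps (1 → 3 → 5 → 7 → 11 → 12 → 13 → 14).

**Three steps most likely to fail**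
1. **Step 6 (macro-RCM)**. Oligomerisation or stalling at the 22-membered ring are the risks.
   - Fallback: change the ring-closing reaction to an intramolecular B-alkyl Suzuki macrocyclisation. Couple a mono-(non-8-enyl) diaryl ether that still carries one Ar–Br with the other arm's alkene hydroborated by 9-BBN, using Pd and a base at high dilution, then hydrogenate.
2. **Step 3 (hindered Ullmann etherification)**. The phenol is 2,6-disubstituted, and the aryl iodide is electron-rich.
   - Fallback: use a Chan–Lam coupling of phenol 5 with 3-bromo-5-methoxyphenylboronic acid (Cu(OAc)2, pyridine, air, CH2Cl2).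
3. **Step 5 (double B-alkyl Suzuki)**. The ortho-substituted Br is hindered, and bis-hydroboration of the diene can give Ar–(CH2)9–Ar cross-links.
   - Fallback: use a Negishi coupling with non-8-enylzinc bromide (made from 9-bromonon-1-ene; Pd-PEPPSI-IPent), which avoids diene bis-hydroboration and B-alkyl transmetalation.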